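The route rests on cutting ring A of unit E (the chromanone that carries the 3,4-dihydroxyphenyl group; unit N carries the 4-hydroxyphenyl group). This phloroglucinol ring has only two links to the remainder, the aryl ether bond O1(E)–C8a(E) and the aryl ketone bond C4(E)–C4a(E). Both arise together when a carboxylate adds to 3,5-bis(benzyloxy)benzyne and its acyl group then shifts to the neighbouring carbon, which gives a 2'-hydroxy-α-arylchalcone with no ring closed. The precursor is an (E)-2,3-diarylacrylic acid: its α-aryl group is C8 of a benzylated 5,7-dioxychromone (the future unit N) and its β-aryl group is the benzylated catechol. Later steps close ring C(E) and set the three stereocentres.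

Key step: step 10

Assumption: the sense of induction of the chiral catalyst of step 12 is taken from the simplest substrates of its reaction class; if a model reaction shows the opposite sense, the mirror-image ligand is used. Step 13 is written for the ligand enantiomer that gives 24, the sense being checked in a model reaction.
Remark: rotation about C3(E)–C8(N) should be slow, so the compounds from step 11 onward may appear as rotamer mixtures that converge on one compound; 3,5-bis(benzyloxy)phenol is taken as a catalogue compound; t-BuPyOx is 4-tert-butyl-2-(2-pyridyl)-4,5-dihydrooxazole and SINpEt·HBF4 is 1,3-bis[1-(1-naphthyl)ethyl]-4,5-dihydroimidazolium tetrafluoroborate.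

Step 1
Reactants: 1 3,5-bis(benzyloxy)phenol
Product: 2 2-bromo-3,5-bis(benzyloxy)phenol
Conditions: NBS (1.0 equiv), CH2Cl2, −78 °C to 0 °C
Reagents that add atoms: N-bromosuccinimide, O=C1CCC(=O)N1Br
Why: Electrophilic aromatic bromination should go ortho to the free hydroxyl group because the para position lies between two benzyloxy groups, and one equivalent of reagent at low temperature limits dibromination, the minor para isomer being removed by chromatography.

Step 2
Reactants: 2 2-bromo-3,5-bis(benzyloxy)phenol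
Product: 5 3,5-bis(benzyloxy)-2-(trimethylsilyl)phenyl trifluoromethanesulfonate, via aryl trimethylsilyl ether 3 (not isolated), via lithium 2-silylphenoxide 4 (not isolated)
Conditions: (Me3Si)2NH, THF, 70 °C; then n-BuLi, THF, −78 °C; then Tf2O, −78 °C
Reagents that add atoms: hexamethyldisilazane, C[Si](C)(C)N[Si](C)(C)C; trifluoromethanesulfonic anhydride, O=S(=O)(OS(=O)(=O)C(F)(F)F)C(F)(F)F
Why: O-Silylation, bromine–lithium exchange and migration of silicon from oxygen to the aryl carbanion (retro-Brook rearrangement) should give the ortho-silyl phenoxide, which is triflated in the same flask, the exchange at −78 °C being faster than deprotonation of the benzyl ethers.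

Step 3
Reactants: 6 2',4',6'-trihydroxyacetophenone
Product: 7 1-[2,4-bis(benzyloxy)-6-hydroxyphenyl]ethanone
Conditions: BnBr (2.1 equiv), K2CO3, DMF, 25 °C
Reagents that add atoms: benzyl bromide, BrCc1ccccc1
Why: Williamson etherification should stop after two benzylations because the remaining hydroxyl group is hydrogen-bonded to the acetyl group and far less nucleophilic.

Step 4
Reactants: 7 1-[2,4-bis(benzyloxy)-6-hydroxyphenyl]ethanone
Product: 8 1-[4,6-bis(benzyloxy)-2-hydroxy-3-iodophenyl]ethanone
Conditions: NIS, CF3CO2H (cat.), MeCN, 0 °C to 25 °C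
Reagents that add atoms: N-iodosuccinimide, O=C1CCC(=O)N1I
Why: Electrophilic aromatic iodination should take the position ortho to the free hydroxyl group (C3'), which is less crowded than the position between the two benzyloxy groups.

Step 5
Reactants: 8 1-[4,6-bis(benzyloxy)-2-hydroxy-3-iodophenyl]ethanone
Product: 10 5,7-bis(benzyloxy)-8-iodo-4H-chromen-4-one, via enaminone 9 (not isolated)
Conditions: Me2NCH(OMe)2, toluene, 100 °C; then conc. HCl, CH2Cl2, 40 °C
Reagents that add atoms: N,N-dimethylformamide dimethyl acetal, COC(OC)N(C)C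
Why: Condensation of the methyl ketone with the amide acetal gives the enaminone, and acid-promoted addition of the phenol with loss of dimethylamine closes the pyranone ring (enaminone route to chromones), which places iodine at C8 because only the hydroxyl group next to it can cyclise.

Step 6
Reactants: 10 5,7-bis(benzyloxy)-8-iodo-4H-chromen-4-one
Product: 11 5,7-bis(benzyloxy)-8-(4,4,5,5-tetramethyl-1,3,2-dioxaborolan-2-yl)-4H-chromen-4-one
Conditions: B2pin2, Pd(OAc)2 (cat.), SPhos, KOAc, 1,4-dioxane, 90 °C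
Reagents that add atoms: bis(pinacolato)diboron, CC1(C)OB(OC1(C)C)B1OC(C)(C)C(C)(C)O1
Why: Miyaura borylation of the aryl iodide should proceed with a bulky biarylphosphine that tolerates the two ortho oxygen substituents, and the weak base KOAc leaves the chromone untouched.

Step 7
Reactants: 12 tert-butyl (triphenylphosphoranylidene)acetate; 13 3,4-bis(benzyloxy)benzaldehyde
Product: 15 tert-butyl (Z)-2-bromo-3-[3,4-bis(benzyloxy)phenyl]prop-2-enoate, via bromo ylide 14 (not isolated)
Conditions: NBS, CH2Cl2, −20 °C; then 13, K2CO3, 25 °C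
Reagents that add atoms: N-bromosuccinimide, O=C1CCC(=O)N1Br
Why: Bromination of the stabilised ylide followed by Wittig olefination in one flask should give the (Z)-bromoacrylate, since a stabilised ylide places the ester trans to the aryl group.

Step 8
Reactants: 11 5,7-bis(benzyloxy)-8-(pinacolboryl)chromone; 15 tert-butyl (Z)-2-bromo-3-[3,4-bis(benzyloxy)phenyl]prop-2-enoate
Product: 16 tert-butyl (E)-3-[3,4-bis(benzyloxy)phenyl]-2-[5,7-bis(benzyloxy)-4-oxo-4H-chromen-8-yl]prop-2-enoate
Conditions: Pd(OAc)2 (cat.), SPhos, K3PO4, toluene–H2O, 80 °C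
Reagents that add atoms: none
Why: Suzuki–Miyaura coupling with retention of alkene geometry should join the hindered arylboronate to the electron-poor vinyl bromide, the dialkylbiarylphosphine speeding transmetalation ahead of protodeboronation.

Step 9
Reactants: 16 tert-butyl (E)-2,3-diarylacrylate
Product: 17 (E)-3-[3,4-bis(benzyloxy)phenyl]-2-[5,7-bis(benzyloxy)-4-oxo-4H-chromen-8-yl]prop-2-enoic acid
Conditions: CF3CO2H, CH2Cl2, 0 °C to 25 °C
Reagents that add atoms: none
Why: Acidolysis of the tert-butyl ester with loss of isobutene avoids aqueous base, which would open the chromone, and the aryl benzyl ethers should survive dilute CF3CO2H at this temperature.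

Step 10
Reactants: 17 (E)-2,3-diarylacrylic acid; 5 3,5-bis(benzyloxy)-2-(trimethylsilyl)phenyl trifluoromethanesulfonate
Product: 19 (E)-1-[2,4-bis(benzyloxy)-6-hydroxyphenyl]-3-[3,4-bis(benzyloxy)phenyl]-2-[5,7-bis(benzyloxy)-4-oxo-4H-chromen-8-yl]prop-2-en-1-one, via 3,5-bis(benzyloxy)benzyne 18 (not isolated)
Conditions: 5 (1.5 equiv), CsF (4 equiv), THF, 110 °C, sealed tube
Reagents that add atoms: none
Why: Fluoride removes the silyl group of 5 and triflate leaves to give aryne 18; the carboxylate of 17 adds to the aryne carbon remote from the flanking benzyloxy group, and the resulting aryl anion attacks the ester carbonyl through a four-membered alkoxide that opens to the phenoxide of the ortho-acylphenol, so that O1(E)–C8a(E) and C4(E)–C4a(E) are formed. The closest known reaction type is the insertion of arynes into the C–O bond of carboxylic acids, cinnamic acids included, which gives ortho-hydroxyaryl ketones. No ring is closed and no stereocentre is formed, and the alkene geometry is of no consequence because step 11 removes it. The regiochemistry on the aryne is secured by the 3-benzyloxy group, which stabilises the adjacent carbanion inductively, distorts the aryne toward attack at the remote carbon and shields the near one, so the acyl group ends between two oxygens with the third oxygen para. Acyl transfer must outrun protonation of the aryl anion, which its intramolecular four-centre geometry, hot THF and excess dry CsF should secure. The bulky α-aryl group should slow oxa-Michael closure, and any flavanone that does form converges in step 11.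

Step 11
Reactants: 19 2'-hydroxy-α-(chromon-8-yl)chalcone
Product: 21 5,7-bis(benzyloxy)-2-[3,4-bis(benzyloxy)phenyl]-3-[5,7-bis(benzyloxy)-4-oxo-4H-chromen-8-yl]-4H-chromen-4-one, via 3-arylflavanone 20 (not isolated)
Conditions: I2 (10 mol %), DMSO, 120 °C
Reagents that add atoms: none
Why: Oxidative cyclisation of a 2'-hydroxychalcone, in which 6-endo oxa-Michael addition of the phenol gives flavanone 20 and iodine then dehydrogenates C2–C3 while DMSO reoxidises the iodide, should give the flavone of unit E and leave the chromone of unit N, which has no enolisable position, unchanged.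

Step 12
Reactants: 21 flavone E–chromone N; 22 4-(benzyloxy)phenylboronic acid
Product: 23 (2S)-5,7-bis(benzyloxy)-2-[4-(benzyloxy)phenyl]-8-{5,7-bis(benzyloxy)-2-[3,4-bis(benzyloxy)phenyl]-4-oxo-4H-chromen-3-yl}chroman-4-one
Conditions: 22 (3 equiv), Pd(OCOCF3)2 (10 mol %), (R)-t-BuPyOx, NH4PF6, H2O, ClCH2CH2Cl, 60 °C
Reagents that add atoms: none
Why: Asymmetric conjugate addition of an arylboronic acid to a chromone by a cationic arylpalladium–pyridinooxazoline complex should set C2(N), the (R)-ligand being expected to deliver the aryl group to the face that gives (S), while the tetrasubstituted flavone of unit E cannot undergo insertion.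

Step 13
Reactants: 23 flavone E–(2S)-flavanone N
Product: 24 5,7-bis(benzyloxy)-2-[3,4-bis(benzyloxy)phenyl]-3-{5,7-bis(benzyloxy)-2-[4-(benzyloxy)phenyl]-4-hydroxychroman-8-yl}chroman-4-ol (unit E 2R,3S, which is 2,3-cis; unit N 2S; both C4 carbinol centres unassigned)
Conditions: Ru(cod)(2-methylallyl)2 (10 mol %), SINpEt·HBF4 (enantiomer that gives 2R,3S in unit E), KOt-Bu, hexane, 70 °C; then 23, toluene, H2 (120 bar), 40 °C
Reagents that add atoms: none
Why: Proposed new method: a chiral ruthenium N-heterocyclic carbene hydride is expected to add hydrogen to C2(E) and C3(E) from the one face chosen by the ligand (syn addition, hence 2,3-cis; a stepwise path with protonation of the C3 enolate anti to the C2 aryl group leads to the same isomer) and then to reduce both carbonyl groups, which locks C3(E) against epimerisation and leaves the benzyl ethers intact, the closest known reaction type being the asymmetric hydrogenation of flavones to cis-flavan-4-ols with this catalyst family, extended here to a 3-aryl, tetrasubstituted flavone.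

Step 14
Reactants: 24 bis(flavan-4-ol)
Product: 25 (2R,3R)-5,7-bis(benzyloxy)-2-[3,4-bis(benzyloxy)phenyl]-3-{(2S)-5,7-bis(benzyloxy)-2-[4-(benzyloxy)phenyl]-4-oxochroman-8-yl}chroman-4-one
Conditions: Dess–Martin periodinane, pyridine, CH2Cl2, 0 °C to 25 °C
Reagents that add atoms: none
Why: Dess–Martin oxidation returns both benzylic carbinols to ketones under buffered, non-enolising conditions, so the cis relation at C2(E)–C3(E) and the configuration at C2(N) should be kept.

Step 15
Reactants: 25 heptabenzyl ether of the target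
Product: 26 (2R,3R)-2-(3,4-dihydroxyphenyl)-5,7-dihydroxy-3-[(2S)-5,7-dihydroxy-2-(4-hydroxyphenyl)-4-oxochroman-8-yl]chroman-4-one
Conditions: H2 (1 atm), Pd/C, EtOAc–MeOH, 25 °C
Reagents that add atoms: none
Why: Hydrogenolysis of the seven benzyl ethers under neutral conditions should free all phenols without epimerising C3(E), the aryl ketones and the cyclic benzylic ethers being slow to reduce at one atmosphere.

Compound list
1 | 3,5-bis(benzyloxy)phenol | Oc1cc(OCc2ccccc2)cc(OCc2ccccc2)c1 | starting material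
2 | 2-bromo-3,5-bis(benzyloxy)phenol | Oc1cc(OCc2ccccc2)cc(OCc2ccccc2)c1Br | intermediate
3 | [2-bromo-3,5-bis(benzyloxy)phenoxy]trimethylsilane | C[Si](C)(C)Oc1cc(OCc2ccccc2)cc(OCc2ccccc2)c1Br | intermediate
4 | lithium 3,5-bis(benzyloxy)-2-(trimethylsilyl)phenoxide | [Li+].[O-]c1cc(OCc2ccccc2)cc(OCc2ccccc2)c1[Si](C)(C)C | intermediate
5 | 3,5-bis(benzyloxy)-2-(trimethylsilyl)phenyl trifluoromethanesulfonate | C[Si](C)(C)c1c(OCc2ccccc2)cc(OCc2ccccc2)cc1OS(=O)(=O)C(F)(F)F | intermediate
6 | 2',4',6'-trihydroxyacetophenone | CC(=O)c1c(O)cc(O)cc1O | starting material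
7 | 1-[2,4-bis(benzyloxy)-6-hydroxyphenyl]ethanone | CC(=O)c1c(O)cc(OCc2ccccc2)cc1OCc1ccccc1 | intermediate
8 | 1-[4,6-bis(benzyloxy)-2-hydroxy-3-iodophenyl]ethanone | CC(=O)c1c(O)c(I)c(OCc2ccccc2)cc1OCc1ccccc1 | intermediate
9 | (E)-1-[4,6-bis(benzyloxy)-2-hydroxy-3-iodophenyl]-3-(dimethylamino)prop-2-en-1-one | CN(C)/C=C/C(=O)c1c(O)c(I)c(OCc2ccccc2)cc1OCc1ccccc1 | intermediate
10 | 5,7-bis(benzyloxy)-8-iodo-4H-chromen-4-one | O=C1C=COc2c1c(OCc1ccccc1)cc(OCc1ccccc1)c2I | intermediate
11 | 5,7-bis(benzyloxy)-8-(4,4,5,5-tetramethyl-1,3,2-dioxaborolan-2-yl)-4H-chromen-4-one | CC1(C)OB(OC1(C)C)c1c(OCc2ccccc2)cc(OCc2ccccc2)c2C(=O)C=COc12 | intermediate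
12 | tert-butyl (triphenylphosphoranylidene)acetate | CC(C)(C)OC(=O)C=P(c1ccccc1)(c1ccccc1)c1ccccc1 | starting material
13 | 3,4-bis(benzyloxy)benzaldehyde | O=Cc1ccc(OCc2ccccc2)c(OCc2ccccc2)c1 | starting material
14 | tert-butyl bromo(triphenylphosphoranylidene)acetate | CC(C)(C)OC(=O)C(Br)=P(c1ccccc1)(c1ccccc1)c1ccccc1 | intermediate
15 | tert-butyl (Z)-2-bromo-3-[3,4-bis(benzyloxy)phenyl]prop-2-enoate | CC(C)(C)OC(=O)/C(Br)=C/c1ccc(OCc2ccccc2)c(OCc2ccccc2)c1 | intermediate
16 | tert-butyl (E)-3-[3,4-bis(benzyloxy)phenyl]-2-[5,7-bis(benzyloxy)-4-oxo-4H-chromen-8-yl]prop-2-enoate | CC(C)(C)OC(=O)/C(=C/c1ccc(OCc2ccccc2)c(OCc2ccccc2)c1)c1c(OCc2ccccc2)cc(OCc2ccccc2)c2C(=O)C=COc12 | intermediate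
17 | (E)-3-[3,4-bis(benzyloxy)phenyl]-2-[5,7-bis(benzyloxy)-4-oxo-4H-chromen-8-yl]prop-2-enoic acid | OC(=O)/C(=C/c1ccc(OCc2ccccc2)c(OCc2ccccc2)c1)c1c(OCc2ccccc2)cc(OCc2ccccc2)c2C(=O)C=COc12 | intermediate
18 | 3,5-bis(benzyloxy)benzyne (1,2-didehydro-3,5-bis(benzyloxy)benzene) | O(Cc1ccccc1)C1=CC(OCc2ccccc2)=CC#C1 | intermediate
19 | (E)-1-[2,4-bis(benzyloxy)-6-hydroxyphenyl]-3-[3,4-bis(benzyloxy)phenyl]-2-[5,7-bis(benzyloxy)-4-oxo-4H-chromen-8-yl]prop-2-en-1-one | O=C(c1c(O)cc(OCc2ccccc2)cc1OCc1ccccc1)/C(=C/c1ccc(OCc2ccccc2)c(OCc2ccccc2)c1)c1c(OCc2ccccc2)cc(OCc2ccccc2)c2C(=O)C=COc12 | intermediate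
20 | 5,7-bis(benzyloxy)-2-[3,4-bis(benzyloxy)phenyl]-3-[5,7-bis(benzyloxy)-4-oxo-4H-chromen-8-yl]chroman-4-one, mixture of stereoisomers | O=C1C=COc2c1c(OCc1ccccc1)cc(OCc1ccccc1)c2C1C(c2ccc(OCc3ccccc3)c(OCc3ccccc3)c2)Oc2cc(OCc3ccccc3)cc(OCc3ccccc3)c2C1=O | intermediate
21 | 5,7-bis(benzyloxy)-2-[3,4-bis(benzyloxy)phenyl]-3-[5,7-bis(benzyloxy)-4-oxo-4H-chromen-8-yl]-4H-chromen-4-one | O=C1C=COc2c1c(OCc1ccccc1)cc(OCc1ccccc1)c2C1=C(c2ccc(OCc3ccccc3)c(OCc3ccccc3)c2)Oc2cc(OCc3ccccc3)cc(OCc3ccccc3)c2C1=O | intermediate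
22 | 4-(benzyloxy)phenylboronic acid | OB(O)c1ccc(OCc2ccccc2)cc1 | starting material
23 | (2S)-5,7-bis(benzyloxy)-2-[4-(benzyloxy)phenyl]-8-{5,7-bis(benzyloxy)-2-[3,4-bis(benzyloxy)phenyl]-4-oxo-4H-chromen-3-yl}chroman-4-one | O=C1C[C@@H](c2ccc(OCc3ccccc3)cc2)Oc2c1c(OCc1ccccc1)cc(OCc1ccccc1)c2C1=C(c2ccc(OCc3ccccc3)c(OCc3ccccc3)c2)Oc2cc(OCc3ccccc3)cc(OCc3ccccc3)c2C1=O | intermediate
24 | 5,7-bis(benzyloxy)-2-[3,4-bis(benzyloxy)phenyl]-3-{5,7-bis(benzyloxy)-2-[4-(benzyloxy)phenyl]-4-hydroxychroman-8-yl}chroman-4-ol; unit E 2R,3S (2,3-cis, the descriptor at C3 differs from that of 25 only because C4 loses rank), unit N 2S, carbinol centres unassigned | OC1C[C@@H](c2ccc(OCc3ccccc3)cc2)Oc2c1c(OCc1ccccc1)cc(OCc1ccccc1)c2[C@H]1C(O)c2c(OCc3ccccc3)cc(OCc3ccccc3)cc2O[C@H]1c1ccc(OCc2ccccc2)c(OCc2ccccc2)c1 | intermediate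
25 | (2R,3R)-5,7-bis(benzyloxy)-2-[3,4-bis(benzyloxy)phenyl]-3-{(2S)-5,7-bis(benzyloxy)-2-[4-(benzyloxy)phenyl]-4-oxochroman-8-yl}chroman-4-one (2,3-cis) | O=C1C[C@@H](c2ccc(OCc3ccccc3)cc2)Oc2c1c(OCc1ccccc1)cc(OCc1ccccc1)c2[C@H]1C(=O)c2c(OCc3ccccc3)cc(OCc3ccccc3)cc2O[C@H]1c1ccc(OCc2ccccc2)c(OCc2ccccc2)c1 | intermediate
26 | (2R,3R)-2-(3,4-dihydroxyphenyl)-5,7-dihydroxy-3-[(2S)-5,7-dihydroxy-2-(4-hydroxyphenyl)-4-oxochroman-8-yl]chroman-4-one (2,3-cis) | O=C1C[C@@H](c2ccc(O)cc2)Oc2c1c(O)cc(O)c2[C@H]1C(=O)c2c(O)cc(O)cc2O[C@H]1c1ccc(O)c(O)c1 | target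

Total steps: 15. Longest linear sequence: 12 steps (from 6 to 26 through steps 3, 4, 5, 6, 8, 9, 10, 11, 12, 13, 14 and 15).

Steps most likely to fail

Step 13 (the step labelled as a proposed new method). The catalyst may fail to turn over at the crowded tetrasubstituted C2(E)=C3(E) bond. Facial selectivity may be poor because the catalyst competes with the bias of the rotamers about C3(E)–C8(N). C3(E) may epimerise before the carbonyl group is reduced. The fallback uses known chemistry, sets out from 19 and comes back at 25, so that 21, 23 and 24 are bypassed. NaOAc in EtOH–THF at 60 °C closes ring C(E) by 6-endo oxa-Michael addition under equilibrating conditions and should give the racemic 2,3-trans flavanone of unit E with chromone N intact F1. Its only enolisable position is C3(E). KN(SiMe3)2 in THF at −78 °C, followed by a hindered phenol as proton source at the same temperature, should protonate the enolate anti to the pseudo-axial C2 aryl group and give the racemic 2,3-cis flavanone F2. The asymmetric arylation of step 12, applied to F2 with 22, then gives 25 together with its unit E (2S,3S) diastereomer F3. F3 is removed by chromatography, at the cost of half the material, and step 15 follows.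

Step 10. The aryl anion may be protonated before the acyl shift, which stops the sequence at the aryl ester. The product phenoxide may be arylated by a second aryne, or the oxa-Michael ring may close early. The fallback sets out from 17, uses bromophenol 2, and comes back at 19 without an aryne. EDC·HCl and DMAP in CH2Cl2 esterify 17 with 2 to give the 2-bromoaryl ester F4. n-BuLi in THF at −100 °C then effects bromine–lithium exchange faster than addition to the chromone. The aryllithium is the same ortho-oxygenated anion, now formed at a defined carbon, and it shifts the acyl group from oxygen to carbon (anionic Fries rearrangement) to give 19 after protonation.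

Step 8. The doubly ortho-oxygenated boronate may protodeboronate or transmetalate too slowly, and the alkene geometry may erode. The fallback sets out from 10 and comes back at 17 by forming the alkene in a condensation. Pd(dba)2 with XPhos couples 10 with the Reformatsky reagent BrZnCH2CO2t-Bu in THF to give the tert-butyl chromon-8-ylacetate F5. CF3CO2H frees the chromon-8-ylacetic acid F6. Perkin condensation of F6 with aldehyde 13 (Ac2O, Et3N, 110 °C) should give the (E)-acid 17 directly, with the two aryl groups cis as is usual for this condensation.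

Further compounds
F1 | step 13 | racemic 2,3-trans 5,7-bis(benzyloxy)-2-[3,4-bis(benzyloxy)phenyl]-3-[5,7-bis(benzyloxy)-4-oxo-4H-chromen-8-yl]chroman-4-one (2R,3S enantiomer drawn) | O=C1C=COc2c1c(OCc1ccccc1)cc(OCc1ccccc1)c2[C@@H]1C(=O)c2c(OCc3ccccc3)cc(OCc3ccccc3)cc2O[C@H]1c1ccc(OCc2ccccc2)c(OCc2ccccc2)c1
F2 | step 13 | racemic 2,3-cis 5,7-bis(benzyloxy)-2-[3,4-bis(benzyloxy)phenyl]-3-[5,7-bis(benzyloxy)-4-oxo-4H-chromen-8-yl]chroman-4-one (2R,3R enantiomer drawn) | O=C1C=COc2c1c(OCc1ccccc1)cc(OCc1ccccc1)c2[C@H]1C(=O)c2c(OCc3ccccc3)cc(OCc3ccccc3)cc2O[C@H]1c1ccc(OCc2ccccc2)c(OCc2ccccc2)c1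
F3 | step 13 | (2S,3S)-5,7-bis(benzyloxy)-2-[3,4-bis(benzyloxy)phenyl]-3-{(2S)-5,7-bis(benzyloxy)-2-[4-(benzyloxy)phenyl]-4-oxochroman-8-yl}chroman-4-one | O=C1C[C@@H](c2ccc(OCc3ccccc3)cc2)Oc2c1c(OCc1ccccc1)cc(OCc1ccccc1)c2[C@@H]1C(=O)c2c(OCc3ccccc3)cc(OCc3ccccc3)cc2O[C@@H]1c1ccc(OCc2ccccc2)c(OCc2ccccc2)c1
F4 | step 10 | 2-bromo-3,5-bis(benzyloxy)phenyl (E)-3-[3,4-bis(benzyloxy)phenyl]-2-[5,7-bis(benzyloxy)-4-oxo-4H-chromen-8-yl]prop-2-enoate | O=C(Oc1cc(OCc2ccccc2)cc(OCc2ccccc2)c1Br)/C(=C/c1ccc(OCc2ccccc2)c(OCc2ccccc2)c1)c1c(OCc2ccccc2)cc(OCc2ccccc2)c2C(=O)C=COc12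
F5 | step 8 | tert-butyl 2-[5,7-bis(benzyloxy)-4-oxo-4H-chromen-8-yl]acetate | CC(C)(C)OC(=O)Cc1c(OCc2ccccc2)cc(OCc2ccccc2)c2C(=O)C=COc12
F6 | step 8 | 2-[5,7-bis(benzyloxy)-4-oxo-4H-chromen-8-yl]acetic acid | OC(=O)Cc1c(OCc2ccccc2)cc(OCc2ccccc2)c2C(=O)C=COc12
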